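**Remark on the chemistry (assumption and locants).** The SMILES assigns no configuration to the C3'–C8'' biaryl axis, so the target is taken as configurationally undefined and no step has to control the axis. Locants: unprimed = chromone of the first unit (rings A and C), single prime = its ring B, double prime = chromone of the second unit (rings A'' and C''), triple prime = its ring B'''.

## The problem

The target is two 5-hydroxy-7-methoxy-2-(4-hydroxyphenyl)chromen-4-one (genkwanin) units joined by one biaryl bond, from C3' of ring B of the first unit to C8'' of ring A'' of the second. This bond is the difficulty: it is flanked by three ortho substituents (4'-OH on one side, 7''-OMe and C8a''–O1'' on the other). A metal-catalysed coupling would need a halide on one hindered carbon and a metal on the other, and C3' of a finished flavone cannot be functionalized selectively while the far more reactive ring A is present. There are no stereocentres, and the axis is not assigned. Six ring oxygens must end up differentiated: methyl ethers at O7 and O7'', free phenols at O5, O5'', O4' and O4'''. A 4'-methyl ether cannot be cleaved beside a 7-methyl ether, so global methyl protection is excluded. The γ-pyrone rings are opened by hot hydroxide, their C2=C3 bonds can be reduced or take up nucleophiles, and the phloroglucinol-type rings A and the free phenols are easily over-halogenated or over-oxidized. The feature that opens the plan is that both halves are the same monomer and that the two carbons to be joined are its innately reactive C–H positions under phenol oxidation. C3' is ortho to the free 4'-OH of ring B, whose para carbon C1' is blocked by the chromone. C8'' is the ring A'' CH between 7''-OMe and O1'' and para to the C5'' oxygen, the most nucleophilic open position of a 5,7-dialkoxychromone. The target is therefore the 3',8''-dehydrodimer of genkwanin.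

## Retrosynthesis

**7 from 6.** The two O–benzyl bonds at O5'' and O4''' are cut last. These are the only protecting groups of the route. Benzyl is chosen because hydrogenolysis touches neither the two methyl ethers nor the pyrones. The precursor 6 is no simpler, but the forward step is a routine hydrogenolysis that must spare the C2=C3 bonds.

**6 from 2 and 3.** The C3'–C8'' bond is cut as a dehydrogenative phenol–arene coupling, C–H plus C–H, following the presumed biosynthetic phenol coupling of two flavone monomers. Cutting the same bond into halide and boronate would require a ring B functionalized at C3', which must be built from scratch. Cutting inside ring A'' would require both chromones to be rebuilt. Here each precursor is half the size of 6 and both come from one compound: genkwanin 2 serves as the phenol, and its dibenzyl ether 3 as the arene. The forward reaction must turn only the 4'-OH of 2 into an electrophile (aryloxyiodane 4, with a trivalent iodine oxidant in a fluorinated alcohol). C8 of 3 must then attack C3' to give dienone 5, which tautomerizes to 6.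

**3 from 2.** The O5–benzyl and O4'–benzyl bonds are cut. A direct self-coupling of 2 would be one step shorter, but the nucleophilic half would then carry a free 5-OH, which is known to steer electrophiles to C6, and a second oxidizable 4'-OH, which invites oligomers. In 3 no OH is left to be oxidized, C6 sits between two alkoxy groups, and C8 is the preferred site, as in the halogenation of 5,7-dialkoxyflavones. The forward step is a double Williamson benzylation, and the chelated 5-OH needs forcing conditions.

**2 from 1.** The O7–CH3 bond is cut. Apigenin 1 is cheap, commercial, and already contains the complete carbon skeleton and oxygen pattern of each half. The forward step must methylate only the most acidic hydroxyl (7-OH) beside 4'-OH and the chelated 5-OH.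

## Roads not taken

**Alternative 1:** The most obvious plan cuts the same C3'–C8'' bond as a Suzuki–Miyaura coupling of two protected flavone halves. 8-Iodo-5,4'-di-O-isopropylgenkwanin A1 would be coupled with the 3'-pinacolboronate A2 to give tetra-O-isopropyl biflavone A3, followed by Lewis acid dealkylation. A1 is easy to make by iodination at C8. A2 is not, because electrophiles attack ring A before C3'; its ring B must be brought in pre-halogenated through a chalcone, an oxidative cyclization and a borylation. The plan needs four protecting groups and a tri-ortho-substituted coupling prone to protodeboronation, and it runs to about ten steps against four. It makes no use of the fact that both halves are the same monomer. It is kept as the fallback for the key step.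

**Alternative 2:** Ring A'' is cut instead of the biaryl bond. Bonds C8''–C8a'', C6''–C7'' and C4a''–C8a'' would be formed in a Danheiser benzannulation of aryl ynol ether A4 with 3-ethoxycyclobutenone A5. The sequence is four-electron ring opening to a vinylketene, [2+2] addition to the ynol ether, a second four-electron opening, six-electron electrocyclization and tautomerization, giving phenol A6. The hindered aryl would be in place from the start and the three oxygens of ring A'' would be differentiated. However, both pyranone rings and ring B''' would still have to be built by two separate acylation and cyclization sequences, the ynol ether is sensitive, and the ethyl ether must later be cleaved selectively. The route would exceed twelve steps and discard the two finished chromones that apigenin provides.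

**Alternative 3:** Both pyranone rings are cut (O1–C2 and C2–C3 of each) and the biaryl is made early. Iodoacetophenone A7 would be coupled with formyl boronic acid A8 to give keto aldehyde A9, followed by an aldol condensation and oxidative cyclization on each side. A9 carries a methyl ketone and an aldehyde in one molecule, which would self-condense under Claisen–Schmidt conditions, so masking and strict sequencing would be needed. The hindered coupling is still required, and each chromone costs two further steps, about ten to twelve in all. The chosen plan forms the same bond without pre-functionalization and buys both chromones ready-made.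

Key step: step 3

## Route

Step 1
Reactants: 1 apigenin (5,7-dihydroxy-2-(4-hydroxyphenyl)-4H-chromen-4-one)
Product: 2 genkwanin (5-hydroxy-2-(4-hydroxyphenyl)-7-methoxy-4H-chromen-4-one)
Conditions: MeI (1.05 equiv), K2CO3 (1.0 equiv), DMF, 0 °C to rt
Reagents that add atoms: iodomethane, CI
Why: Williamson etherification of the mono-phenoxide; 7-OH is the most acidic hydroxyl (a vinylogous acid through ring A to the C4 carbonyl), 5-OH is held in a hydrogen bond to C4=O and 4'-OH is less acidic, so one equivalent of base and electrophile should methylate O7 preferentially.

Step 2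
Reactants: 2 genkwanin
Product: 3 5,4'-di-O-benzylgenkwanin (5-(benzyloxy)-2-[4-(benzyloxy)phenyl]-7-methoxy-4H-chromen-4-one)
Conditions: BnBr (3 equiv), K2CO3 (4 equiv), Bu4NI (cat.), DMF, 70 °C
Reagents that add atoms: benzyl bromide, BrCc1ccccc1
Why: Double Williamson etherification; 4'-OH reacts first, and the chelated 5-OH needs excess reagent and heat, as is usual for 5-O-alkylation of 5-hydroxyflavones.

Step 3
Reactants: 2 genkwanin (1 equiv); 3 5,4'-di-O-benzylgenkwanin (3 equiv, excess recovered)
Product: 6 5'',4'''-di-O-benzyl derivative of the target, via aryloxyiodane 4 (not isolated), via cyclohexadienone adduct 5 (not isolated)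
Conditions: PhI(OCOCF3)2 (1.0 equiv, added slowly), (CF3)2CHOH–CH2Cl2, 4 Å MS, -30 °C to 0 °C
Reagents that add atoms: none
Why: Proposed new method: the closest known reaction type is the oxidative cross-coupling of para-substituted phenols with alkoxyarenes by trivalent iodine reagents in fluorinated alcohols, which joins the carbon ortho to the phenolic OH to the most nucleophilic arene CH; it has not been shown for a 4'-hydroxyflavone as the phenol or for ring A of a chromone as the arene. PhI(OCOCF3)2 should exchange one trifluoroacetate for the only free, non-chelated OH in the flask, the 4'-OH of 2 (the site at which this reagent is known to dearomatize 4'-hydroxyflavones to 1'-hydroxy para-quinols in wet solvent), giving aryloxyiodane 4, whose O–I bond is polarized by the hydrogen-bond-donating, non-nucleophilic solvent so that ring B becomes electrophilic at C3' and C1'. C8 of 3 should then attack C3' with loss of PhI and trifluoroacetate to give cyclohexa-2,4-dienone 5, and enolization restores ring B to give 6; no ring is closed, the sp3 carbon C3' of 5 is transient, and the new axis is not configurationally defined. Oxidation of 2 and not of 3 is secured by the substrates: 3 has no OH to bind iodine, and the chelated 5-OH of 2 should exchange far more slowly than its 4'-OH. Ortho attack at C3' is favoured because the para carbon C1' already carries the chromone, so attack there by the doubly flanked C8 would build a congested quaternary carbon, and because water, which would add at C1', is excluded by molecular sieves. On the nucleophile the site is secured by the 5-O-benzyl group: C8 is para to this donor and ortho to OMe and O1, whereas C6 is squeezed between two alkoxy groups (the same preference that directs halogenation of 5,7-dialkoxyflavones to C8), and the 4-benzyloxyphenyl ring is deactivated by the chromone. Self-coupling of 2 through its own ring A is held back by the excess of 3, by slow addition of the oxidant and by the lower nucleophilicity of the hydrogen-bonded ring A of 2, and a second arylation at C5' is limited by making 2 the limiting reagent.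

Step 4
Reactants: 6 5'',4'''-di-O-benzyl derivative of the target
Product: 7 target
Conditions: H2 (1 atm), Pd/C (10 wt% Pd on carbon), THF–MeOH, rt
Reagents that add atoms: none
Why: Catalytic hydrogenolysis of the two benzyl aryl ethers; the methyl ethers, the phenols and the chromone C2=C3 bonds should be untouched under these mild conditions if the reaction is stopped once debenzylation is complete.

## Compound list

1 | apigenin, 5,7-dihydroxy-2-(4-hydroxyphenyl)-4H-chromen-4-one | O=c1cc(-c2ccc(O)cc2)oc2cc(O)cc(O)c12 | starting material
2 | genkwanin, 5-hydroxy-2-(4-hydroxyphenyl)-7-methoxy-4H-chromen-4-one | COc1cc(O)c2c(=O)cc(-c3ccc(O)cc3)oc2c1 | intermediate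
3 | 5,4'-di-O-benzylgenkwanin, 5-(benzyloxy)-2-[4-(benzyloxy)phenyl]-7-methoxy-4H-chromen-4-one | COc1cc(OCc2ccccc2)c2c(=O)cc(-c3ccc(OCc4ccccc4)cc3)oc2c1 | intermediate
4 | aryloxyiodane of 2, [4-(5-hydroxy-7-methoxy-4-oxo-4H-chromen-2-yl)phenoxy](phenyl)(trifluoroacetoxy)-λ3-iodane | COc1cc(O)c2c(=O)cc(-c3ccc(OI(OC(=O)C(F)(F)F)c4ccccc4)cc3)oc2c1 | intermediate (not isolated)
5 | cyclohexa-2,4-dienone tautomer of 6: ring B as a cyclohexa-2,4-dien-1-one (C4'=O) carrying H and the 8-yl group of 3 on the sp3 carbon C3' and the genkwanin chromon-2-yl group on C1'; racemic at C3', transient | COc1cc(O)c2c(=O)cc(C3=CC(c4c(OC)cc(OCc5ccccc5)c5c(=O)cc(-c6ccc(OCc7ccccc7)cc6)oc45)C(=O)C=C3)oc2c1 | intermediate (not isolated)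
6 | 2-{3-[5-(benzyloxy)-2-(4-(benzyloxy)phenyl)-7-methoxy-4-oxo-4H-chromen-8-yl]-4-hydroxyphenyl}-5-hydroxy-7-methoxy-4H-chromen-4-one | COc1cc(O)c2c(=O)cc(-c3ccc(O)c(-c4c(OC)cc(OCc5ccccc5)c5c(=O)cc(-c6ccc(OCc7ccccc7)cc6)oc45)c3)oc2c1 | intermediate
7 | target | COc1cc(O)c2c(=O)cc(-c3ccc(O)c(-c4c(OC)cc(O)c5c(=O)cc(-c6ccc(O)cc6)oc45)c3)oc2c1 | target

## Step count and least certain steps

Total step count: 4. Longest linear sequence: 4 steps (1 → 2 → 3 → 6 → 7); compound 2 enters the key step a second time as the coupling partner.

**Step 3 (key step, Proposed new method).** The aryloxyiodane 4 may be captured by something other than C8 of 3. Possible diversions are self-coupling of 2 through C6 or C8 of its own ring A, C–O coupling through a phenolic oxygen, dearomatization at C1' by traces of water, and attack by C6 or C3 of 3. The cause is that ring A of 3 is conjugated to the C4 carbonyl and so is a weaker π-nucleophile than the polyalkoxybenzenes for which this reaction type is established. Re-oxidation of the product phenol and a second arylation at C5' are further risks.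

The fallback uses known chemistry; it sets out from 3 and comes back to the route at 7. Compound 3 is iodinated at C8 (N-iodosuccinimide, CF3CO2H cat., MeCN) to give 5-(benzyloxy)-2-[4-(benzyloxy)phenyl]-8-iodo-7-methoxy-4H-chromen-4-one F1. The partner is built with ring B already functionalized. Commercial 2',6'-dihydroxy-4'-methoxyacetophenone is monobenzylated (BnBr, K2CO3, acetone) to 1-[2-(benzyloxy)-6-hydroxy-4-methoxyphenyl]ethan-1-one F2. Commercial 3-bromo-4-hydroxybenzaldehyde is benzylated to 4-(benzyloxy)-3-bromobenzaldehyde F3. Claisen–Schmidt condensation of the two (KOH, EtOH) gives (E)-1-[2-(benzyloxy)-6-hydroxy-4-methoxyphenyl]-3-[4-(benzyloxy)-3-bromophenyl]prop-2-en-1-one F4. Oxidative cyclization (I2 cat., DMSO, 130 °C) gives 5-(benzyloxy)-2-[4-(benzyloxy)-3-bromophenyl]-7-methoxy-4H-chromen-4-one F5. Miyaura borylation (B2pin2, PdCl2(dppf), KOAc, dioxane, 90 °C) gives the 3'-pinacolboronate F6. Suzuki–Miyaura coupling of F1 with F6 (Pd(PPh3)4, K3PO4, DMF–H2O, 90 °C) gives the 5,5'',4',4'''-tetra-O-benzyl derivative F7 of the target. Hydrogenolysis under the conditions of step 4 gives 7.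

**Step 1.** Site selectivity may be lost through methylation at O4' as well, because the 7- and 4'-phenoxides equilibrate and their acidity difference is modest. The fallback sets out from 1 and comes back at 2. Peracetylation (Ac2O, pyridine) gives apigenin triacetate F8. Selective removal of the most labile 7-O-acetyl group (PhSH, imidazole, N-methylpyrrolidone, 0 °C) gives 5,4'-di-O-acetylapigenin F9. Mitsunobu methylation of the single free OH (MeOH, PPh3, diisopropyl azodicarboxylate, THF) gives 5,4'-di-O-acetylgenkwanin F10. K2CO3 in MeOH removes both acetates to give 2.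

**Step 4.** Over-reduction may saturate one or both C2=C3 bonds to flavanones. The reaction may also stall because partly debenzylated material is poorly soluble or because iodine-containing traces from step 3 poison the catalyst. The fallback sets out from 6 and comes back at 7 without a new compound. It is a Lewis acid dealkylation with BCl3 and pentamethylbenzene as benzyl cation scavenger in CH2Cl2 at -78 °C. This should cleave the peri 5''-O-benzyl group through chelation and the 4'''-O-benzyl group by ionization, while the methyl ethers at O7 and O7'', which are not peri to a carbonyl, should stay.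

## Further compounds

F1 | step 3 | 5-(benzyloxy)-2-[4-(benzyloxy)phenyl]-8-iodo-7-methoxy-4H-chromen-4-one | COc1cc(OCc2ccccc2)c2c(=O)cc(-c3ccc(OCc4ccccc4)cc3)oc2c1I
F2 | step 3 | 1-[2-(benzyloxy)-6-hydroxy-4-methoxyphenyl]ethan-1-one | CC(=O)c1c(O)cc(OC)cc1OCc1ccccc1
F3 | step 3 | 4-(benzyloxy)-3-bromobenzaldehyde | O=Cc1ccc(OCc2ccccc2)c(Br)c1
F4 | step 3 | (E)-1-[2-(benzyloxy)-6-hydroxy-4-methoxyphenyl]-3-[4-(benzyloxy)-3-bromophenyl]prop-2-en-1-one | COc1cc(O)c(C(=O)/C=C/c2ccc(OCc3ccccc3)c(Br)c2)c(OCc2ccccc2)c1
F5 | step 3 | 5-(benzyloxy)-2-[4-(benzyloxy)-3-bromophenyl]-7-methoxy-4H-chromen-4-one | COc1cc(OCc2ccccc2)c2c(=O)cc(-c3ccc(OCc4ccccc4)c(Br)c3)oc2c1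
F6 | step 3 | 5-(benzyloxy)-2-[4-(benzyloxy)-3-(4,4,5,5-tetramethyl-1,3,2-dioxaborolan-2-yl)phenyl]-7-methoxy-4H-chromen-4-one | COc1cc(OCc2ccccc2)c2c(=O)cc(-c3ccc(OCc4ccccc4)c(B4OC(C)(C)C(C)(C)O4)c3)oc2c1
F7 | step 3 | 5,5'',4',4'''-tetra-O-benzyl derivative of the target | COc1cc(OCc2ccccc2)c2c(=O)cc(-c3ccc(OCc4ccccc4)c(-c4c(OC)cc(OCc5ccccc5)c5c(=O)cc(-c6ccc(OCc7ccccc7)cc6)oc45)c3)oc2c1
F8 | step 1 | apigenin triacetate, 5,7-diacetoxy-2-(4-acetoxyphenyl)-4H-chromen-4-one | CC(=O)Oc1ccc(cc1)-c1cc(=O)c2c(OC(C)=O)cc(OC(C)=O)cc2o1
F9 | step 1 | 5,4'-di-O-acetylapigenin, 5-acetoxy-2-(4-acetoxyphenyl)-7-hydroxy-4H-chromen-4-one | CC(=O)Oc1ccc(cc1)-c1cc(=O)c2c(OC(C)=O)cc(O)cc2o1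
F10 | step 1 | 5,4'-di-O-acetylgenkwanin, 5-acetoxy-2-(4-acetoxyphenyl)-7-methoxy-4H-chromen-4-one | CC(=O)Oc1ccc(cc1)-c1cc(=O)c2c(OC(C)=O)cc(OC)cc2o1
F0 | step 4 | none | none
A1 | alternative 1 | 8-iodo-5-isopropoxy-2-(4-isopropoxyphenyl)-7-methoxy-4H-chromen-4-one | COc1cc(OC(C)C)c2c(=O)cc(-c3ccc(OC(C)C)cc3)oc2c1I
A2 | alternative 1 | 5-isopropoxy-2-[4-isopropoxy-3-(4,4,5,5-tetramethyl-1,3,2-dioxaborolan-2-yl)phenyl]-7-methoxy-4H-chromen-4-one | COc1cc(OC(C)C)c2c(=O)cc(-c3ccc(OC(C)C)c(B4OC(C)(C)C(C)(C)O4)c3)oc2c1
A3 | alternative 1 | 5,5'',4',4'''-tetra-O-isopropyl derivative of the target | COc1cc(OC(C)C)c2c(=O)cc(-c3ccc(OC(C)C)c(-c4c(OC)cc(OC(C)C)c5c(=O)cc(-c6ccc(OC(C)C)cc6)oc45)c3)oc2c1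
A4 | alternative 2 | methyl 4-(benzyloxy)-3-(methoxyethynyl)benzoate | COC#Cc1cc(C(=O)OC)ccc1OCc1ccccc1
A5 | alternative 2 | 3-ethoxycyclobut-2-en-1-one | CCOC1=CC(=O)C1
A6 | alternative 2 | methyl 4-(benzyloxy)-3-(4-ethoxy-2-hydroxy-6-methoxyphenyl)benzoate | COC(=O)c1ccc(OCc2ccccc2)c(-c2c(O)cc(OCC)cc2OC)c1
A7 | alternative 3 | 1-[6-(benzyloxy)-2-hydroxy-3-iodo-4-methoxyphenyl]ethan-1-one | CC(=O)c1c(O)c(I)c(OC)cc1OCc1ccccc1
A8 | alternative 3 | [2-(benzyloxy)-5-formylphenyl]boronic acid | O=Cc1ccc(OCc2ccccc2)c(B(O)O)c1
A9 | alternative 3 | 3-[3-acetyl-4-(benzyloxy)-2-hydroxy-6-methoxyphenyl]-4-(benzyloxy)benzaldehyde | CC(=O)c1c(OCc2ccccc2)cc(OC)c(-c2cc(C=O)ccc2OCc2ccccc2)c1O
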